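(The data stem from a simulated flask with constants of no real substance; noise was put on by code.)

X cannot come from D that is not there, and the east run, which is this very flask, reads D at 0% after 3.00 h. D is the limiting reagent here.

| flask | D | Z | temperature | remark | time |
|---|---|---|---|---|---|
| east | 0.40 M | 0.1 mol% | 70 °C | the very flask that is asked about, followed so far |  |
| north-west | 0.20 M | 0.1 mol% | 76 °C | run made earlier |  |
| flask | 0.40 M | 0.1 mol% | 70 °C |  | 5.0 h |

- east (time / h: X / %, D / %): 0.417: 20.8, 62.4; 1.00: 41.8, 9.9; 2.00: 42.3, 0.5; 3.00: 44.7, 0
- north-west (time / h: X / %, D / %): 0.200: 13.2, 66.0; 0.500: 23.1, 11.3; 1.00: 25.7, 0; 2.50: 24.7, 0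

(standard deviation of a reading: 1 percentage point)

- oak: change nothing and wait 2.5 h more
- larch: at 5.0 h take out 90% of the X then present, then wait 2.5 h
- cedar: at 5.0 h add Z, 50.0% of the amount charged, then wait 2.5 h
- ash: at 5.0 h raise the temperature by 25 K, then wait 2.5 h

- solid, in amounts per volume of the solution: D
- removed X is counted in
- the earlier runs were read with a standard deviation of 1 percentage point
- at the start none of D is in solution
- additions bring no volume worth counting

- X, in percent of the D first charged, at 5.0 h
- the option that brings most further X ("none" if no option brings more than 2 percentage points) (oak / larch / cedar / ash / none)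
- X present, with what was taken out counted in, in percent of the D first charged, after oak
- X present, with what was taken out counted in, in percent of the D first charged, after larch

Follow one molecule of D in the east flask. It reacts, then takes a fork: to X, or elsewhere. Count its chances from the last east reading:

odds = 44.7% / 55.3% = 0.808

Call this the X odds, the X made against the D lost otherwise over a whole run; it is a run-long selectivity factor. Then price any further gain:

further X = D left × odds / (1 + odds) = 0% × 0.447 = 0 percentage points

Now turn each setting by hand, for the east flask.

Wait: D left stays at that reading, so reckon no gain.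

Take out X: the north-west run reads X at 25.7%, then 24.7%, with D at 0%. Nothing there shows a flow back to X, so reckon no gain, with a small doubt.

Add Z: in the east readings the share of used D that became X falls from 55.3% to 40.0%, which fits a fading Z. Assume the odds rise in step with Z. They still multiply the same D left, so reckon no gain.

Heat: this may shift the odds, but the product stands as before.

Commit to X near 44.7% at 5.0 h, and to no option.

The forecast gives 43.7% (42.2% to 45.3%), best none, oak 43.7%, larch 43.9%: “X stalls because substrate has run out”. My figure stands above its 43.7% by 1 point.

The flask gives 44.6% at 5.0 h. The gains are oak 0 points, larch 0 points, cedar 0 points, ash 0 points, so best is none; oak ends at 44.6%, larch at 44.6%.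

    D ⇌ G, rate k1*(cs1 - [G]) while solid is left; crystals form when [G] > cs1 (solubility = 0.170 M, k = 5.90 × 10⁻⁴ /s)
    G → E (k = 6.80 × 10⁻⁴ /s, Ea = 94.0 kJ/mol)
    G + Z → Z + X (k = 80.0 /M/s, Ea = 41.0 kJ/mol)
    G → L (k = 0.0170 /s, Ea = 87.0 kJ/mol)
    Z → J (k = 4.00 × 10⁻⁴ /s, Ea = 108 kJ/mol)
    (constants at 70 °C)

Read the odds in the flask at 5.00 h: X 44.6% against L and E together 55.4%, which is 0.804. Change the charge of Z to upset the forecast's "now": at 0.081 mol% or 0.12 mol% the flask's answer has moved by 5 points. Take the neighbour flask with 0.25 mol% of Z instead of 0.1 mol%, the other charges and the time held. Scale the odds with Z: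

odds = 0.808 × 2.50 = 2.02, X = 66.9%

That neighbour flask gives 66.0%.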